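**Strategy.** Both phenolic C–O bonds are disconnected together: C2–O on the dibromo ring A and C2'–O on the tribromo ring B. This leads back to 2,2',3,4,4'-pentabromodiphenyl ether 10. The feature exploited is that bromine occupies C4, C6, C4' and C6'. C2 and C2' are therefore the only positions ortho or para to the bridging oxygen that still bear hydrogen. Anodic oxidation of 10 in trifluoroacetic acid should place a trifluoroacetoxy group on each of these carbons in one electrolysis, and methanolysis then frees the diol. Ether 10 is built unsymmetrically, so the meta bromine C5'–Br is set by lithiation while only one ring offers a C–H between two bromines.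

Key step: step 4

Numbering (used for every compound): C1 and C1' carry the ether oxygen. Ring A has OH at C2, H at C3 and C5, and Br at C4 and C6. Ring B has OH at C2', H at C3', and Br at C4', C5' and C6'.

Structure check: deleting both hydroxyl groups of 15 gives exactly 10 (ring A 2,4-dibromophenyl, ring B 2,3,4-tribromophenyl).

Remark on the chemistry: a shorter entry through symmetric 2,2',4,4'-tetrabromodiphenyl ether was set aside. Both of its rings hold the same acidic C–H, so a single metalation would be statistical and would leave congeners that are hard to separate. One extra step buys full site control.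

Assumption: 13 is moisture-sensitive and is isolated only as a water-free concentrate.

**Step 1**
Reactants: 1 2,4-dibromophenol; 2 diphenyliodonium trifluoromethanesulfonate
Product: 4 2,4-dibromo-1-phenoxybenzene, via potassium 2,4-dibromophenolate 3 (not isolated)
Conditions: KOt-Bu (1.1 equiv), THF, 0 °C, 15 min; then 2 (1.2 equiv), 40 °C
Reagents that add atoms: diphenyliodonium trifluoromethanesulfonate, c1ccc(cc1)[I+]c1ccccc1.[O-]S(=O)(=O)C(F)(F)F
Why: Metal-free O-arylation of a phenolate with a diaryliodonium salt (ligand exchange and ligand coupling at trivalent iodine) is a known route to diaryl ethers, works for ortho-halogenated phenols and leaves the C–Br bonds untouched, which a copper- or palladium-catalysed etherification would not guarantee.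

**Step 2**
Reactants: 4 2,4-dibromo-1-phenoxybenzene; 5 1,2-dibromo-1,1,2,2-tetrachloroethane
Product: 7 1,2,3-tribromo-4-phenoxybenzene, via (2,6-dibromo-3-phenoxyphenyl)lithium 6 (not isolated)
Conditions: LiN(i-Pr)2 (1.1 equiv), THF, −78 °C, 1 h; then 5 (1.3 equiv) in THF, −78 °C, then to rt
Reagents that add atoms: 1,2-dibromo-1,1,2,2-tetrachloroethane, BrC(Cl)(Cl)C(Cl)(Cl)Br
Why: Deprotonative lithiation with a lithium amide followed by halophilic bromine transfer is known for 1,3-dibromoarenes, whose C–H between the two bromines is by far the most acidic, and since only ring B of 4 has such a site, the bromine at C5' enters once and at one place.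

**Step 3**
Reactants: 7 1,2,3-tribromo-4-phenoxybenzene; 8 bromine
Product: 10 2,2',3,4,4'-pentabromodiphenyl ether, via 2,3,4,4'-tetrabromodiphenyl ether 9 (not isolated)
Conditions: 8 (2.05 equiv), FeBr3 (5 mol%), CH2Cl2, 0 °C to rt, dark; recrystallisation
Reagents that add atoms: bromine, BrBr
Why: Electrophilic aromatic bromination is steered by the ether oxygen first to the para carbon C4 and then to the ortho carbon C6 of the unsubstituted ring A, which is far more electron-rich than the tribrominated ring B, and each bromine slows the next substitution, so two equivalents should stop at 10.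

**Step 4**
Reactants: 10 2,2',3,4,4'-pentabromodiphenyl ether; 11 trifluoroacetic acid
Product: 13 3,4,5-tribromo-2-[2,4-dibromo-6-(trifluoroacetoxy)phenoxy]phenyl trifluoroacetate (bis(trifluoroacetate) of the target), via ring A mono(trifluoroacetate) 12 (not isolated)
Conditions: boron-doped diamond anode, Pt cathode, divided cell (glass frit), Bu4NBF4 (0.1 M), CF3CO2H/CH2Cl2 3:1, (CF3CO)2O (5 vol%), 10 mM in 10, 5 mA cm-2, about 5 F mol-1 (4 F mol-1 in theory), 0 °C; evaporation, trituration with dry hexane/CH2Cl2, no aqueous work-up
Reagents that add atoms: trifluoroacetic acid, OC(=O)C(F)(F)F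
Why: Proposed new method: loss of one electron at the diamond anode should turn 10 into its radical cation, whose hole rests on the bridging oxygen and mainly on the less brominated ring A; trifluoroacetic acid adds at C2, and a second electron and the C2 proton leave to give ester 12 (electron transfer, addition, electron transfer, deprotonation). The acyloxy group makes ring A the poorer donor, so the next hole should fall on oxygen and ring B, the same sequence at C2' gives 13, and 13, now the hardest species to oxidise, should persist. The closest known reaction type is anodic C–H trifluoroacetoxylation of benzene, halobenzenes and other deactivated arenes with later hydrolysis to phenols, which has not been shown for two sites in one pass or for a pentabrominated diaryl ether. No ring closes and no stereocentre is formed. The step needs C2 and C2' to win over C3, C5 and C3': they are the only hydrogen-bearing carbons ortho or para to the ether oxygen, the strongest donor present, whereas addition at the brominated carbons C4, C6, C4' and C6' can only revert because no proton is there to lose. The divided cell keeps the C–Br bonds from cathodic cleavage, and the anhydride removes water so that no free phenol meets the anode.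

**Step 5**
Reactants: 13 bis(trifluoroacetate) of the target
Product: 15 3,4,5-tribromo-2-(2,4-dibromo-6-hydroxyphenoxy)phenol, via ring A mono(trifluoroacetate) of the target 14 (not isolated)
Conditions: NaHCO3 (0.2 equiv), MeOH, 0 °C to rt; evaporation, pH 4 buffer wash
Reagents that add atoms: none
Why: Base-catalysed transesterification (methanolysis) cleaves aryl trifluoroacetates, among the most activated esters, under very mild conditions, the hydrogen carbonate is too weak to trigger a Smiles-type aryl migration or attack on C–Br, and the ester of the more acidic ring B phenol should leave first.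

**Compound list**
1 | 2,4-dibromophenol | Oc1ccc(Br)cc1Br | starting material
2 | diphenyliodonium trifluoromethanesulfonate | c1ccc(cc1)[I+]c1ccccc1.[O-]S(=O)(=O)C(F)(F)F | starting material
3 | potassium 2,4-dibromophenolate | [K+].[O-]c1ccc(Br)cc1Br | intermediate
4 | 2,4-dibromo-1-phenoxybenzene | Brc1ccc(Oc2ccccc2)c(Br)c1 | intermediate
5 | 1,2-dibromo-1,1,2,2-tetrachloroethane | BrC(Cl)(Cl)C(Cl)(Cl)Br | starting material
6 | (2,6-dibromo-3-phenoxyphenyl)lithium | [Li]c1c(Br)ccc(Oc2ccccc2)c1Br | intermediate
7 | 1,2,3-tribromo-4-phenoxybenzene | Brc1ccc(Oc2ccccc2)c(Br)c1Br | intermediate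
8 | bromine | BrBr | starting material
9 | 2,3,4,4'-tetrabromodiphenyl ether, 1,2,3-tribromo-4-(4-bromophenoxy)benzene | Brc1ccc(Oc2ccc(Br)c(Br)c2Br)cc1 | intermediate
10 | 2,2',3,4,4'-pentabromodiphenyl ether, 1,2,3-tribromo-4-(2,4-dibromophenoxy)benzene | Brc1ccc(Oc2ccc(Br)c(Br)c2Br)c(Br)c1 | intermediate
11 | trifluoroacetic acid | OC(=O)C(F)(F)F | starting material
12 | ring A mono(trifluoroacetate), 3,5-dibromo-2-(2,3,4-tribromophenoxy)phenyl trifluoroacetate | FC(F)(F)C(=O)Oc1cc(Br)cc(Br)c1Oc1ccc(Br)c(Br)c1Br | intermediate
13 | bis(trifluoroacetate) of the target, 3,4,5-tribromo-2-[2,4-dibromo-6-(trifluoroacetoxy)phenoxy]phenyl trifluoroacetate | FC(F)(F)C(=O)Oc1cc(Br)cc(Br)c1Oc1c(OC(=O)C(F)(F)F)cc(Br)c(Br)c1Br | intermediate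
14 | ring A mono(trifluoroacetate) of the target, 3,5-dibromo-2-(2,3,4-tribromo-6-hydroxyphenoxy)phenyl trifluoroacetate | FC(F)(F)C(=O)Oc1cc(Br)cc(Br)c1Oc1c(O)cc(Br)c(Br)c1Br | intermediate
15 | 3,4,5-tribromo-2-(2,4-dibromo-6-hydroxyphenoxy)phenol | Oc1cc(Br)cc(Br)c1Oc1c(O)cc(Br)c(Br)c1Br | target

Total step count: 5. Longest linear sequence: 5 steps (1, 4, 7, 10, 13, 15).

**Steps most likely to fail**

1. **Step 4 (labelled step).**
 - Main risk: once ring A carries its ester, the potential needed to put a hole on ring B may lie beyond the anodic limit of the medium. The electrolysis would then stall half-way or turn to oxidation of solvent and electrolyte.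
 - Further leaks: nucleophile capture at C3, where the bromine lone pairs also support charge and where electrophilic bromination of 2,4-dibromophenoxy rings is known to enter; loss of bromine after ipso attack; and bond formation between C2 and C2'.
 - Fallback (known chemistry, both oxygens brought in with the building blocks): it sets out from bromine 8 and comes back at target 15. Commercial guaiacol (COc1ccccc1O) is tribrominated with 8 in AcOH. The free hydroxyl steers to its para and ortho carbons (later C4' and C6') and the methoxy group to its para carbon (later C5'), which gives 2,3,4-tribromo-6-methoxyphenol F1. F1 then undergoes SNAr on commercial 3,5-dibromo-2-fluorobenzaldehyde (O=Cc1cc(Br)cc(Br)c1F; K2CO3, DMAc, 110 °C). Only the fluorine is activated by the ortho formyl group, so the product is 3,5-dibromo-2-(2,3,4-tribromo-6-methoxyphenoxy)benzaldehyde F2. Baeyer–Villiger oxidation (mCPBA, CH2Cl2, reflux) leads to 3,5-dibromo-2-(2,3,4-tribromo-6-methoxyphenoxy)phenyl formate F3. Methanolysis (catalytic K2CO3, MeOH) gives 3,5-dibromo-2-(2,3,4-tribromo-6-methoxyphenoxy)phenol F4. BBr3 (CH2Cl2, −78 °C to rt) cleaves the methyl ether to 15.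

2. **Step 2.**
 - Risk: the ortho-bromoaryllithium may lose LiBr to an aryne, or bromine may migrate between aryl anions before the quench. Both would scramble the halogen pattern.
 - Fallback (no carbanion next to bromine): it sets out from 2 and comes back at 7. Commercial 2,3-dibromophenol (Oc1cccc(Br)c1Br) is brominated para to the hydroxyl with Bu4NBr3 (CH2Cl2/MeOH, rt) to give 2,3,4-tribromophenol F5. KOt-Bu converts it into potassium 2,3,4-tribromophenolate F6, which 2 O-phenylates as in step 1 to give 7.

3. **Step 3.**
 - Risk: bromination may run past the second bromine or enter ring A meta to oxygen. The Lewis acid and HBr may also move bromine within the crowded ring B.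
 - Fallback (ring A arrives with its bromines in place, and the last bromine comes from an amine): it sets out from 1 and comes back at 10. Commercial 1,2-dibromo-3-fluorobenzene (Fc1cccc(Br)c1Br) is nitrated para to fluorine (HNO3, H2SO4, 0 °C) to give 2,3-dibromo-1-fluoro-4-nitrobenzene F7. SNAr with 1 (K2CO3, DMF, 60 °C) displaces the fluoride para to the nitro group and gives 2,3-dibromo-1-(2,4-dibromophenoxy)-4-nitrobenzene F8. Fe and NH4Cl (EtOH/H2O, 70 °C) reduce it to 2,3-dibromo-4-(2,4-dibromophenoxy)aniline F9. A Sandmeyer-type bromination (t-BuONO, CuBr2, MeCN, 60 °C) gives 10.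

**Further compounds**
F1 | step 4 | 2,3,4-tribromo-6-methoxyphenol | COc1cc(Br)c(Br)c(Br)c1O
F2 | step 4 | 3,5-dibromo-2-(2,3,4-tribromo-6-methoxyphenoxy)benzaldehyde | O=Cc1cc(Br)cc(Br)c1Oc1c(OC)cc(Br)c(Br)c1Br
F3 | step 4 | 3,5-dibromo-2-(2,3,4-tribromo-6-methoxyphenoxy)phenyl formate | O=COc1cc(Br)cc(Br)c1Oc1c(OC)cc(Br)c(Br)c1Br
F4 | step 4 | 3,5-dibromo-2-(2,3,4-tribromo-6-methoxyphenoxy)phenol | Oc1cc(Br)cc(Br)c1Oc1c(OC)cc(Br)c(Br)c1Br
F5 | step 2 | 2,3,4-tribromophenol | Oc1ccc(Br)c(Br)c1Br
F6 | step 2 | potassium 2,3,4-tribromophenolate | [K+].[O-]c1ccc(Br)c(Br)c1Br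
F7 | step 3 | 2,3-dibromo-1-fluoro-4-nitrobenzene | Fc1ccc([N+](=O)[O-])c(Br)c1Br
F8 | step 3 | 2,3-dibromo-1-(2,4-dibromophenoxy)-4-nitrobenzene | O=[N+]([O-])c1ccc(Oc2ccc(Br)cc2Br)c(Br)c1Br
F9 | step 3 | 2,3-dibromo-4-(2,4-dibromophenoxy)aniline | Nc1ccc(Oc2ccc(Br)cc2Br)c(Br)c1Br
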